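## Structural features

The target is a cyclohexene (ring atoms C1–C6, C4=C5) cis-fused to an oxirane across C1–C6, a 7-oxabicyclo[4.1.0]hept-4-ene. C1 is fully substituted: it carries the oxirane oxygen, the benzoyloxymethyl carbon C7, C2 and C6. Four contiguous stereocentres run C6–C1–C2–C3: the C2 methoxy group is cis to the oxirane oxygen, and the C3 benzoate is trans to the C2 methoxy group (1R,2S,3R,6R). The C4=C5 bond makes the oxirane a vinyl oxirane (C6 is allylic) and the C3 benzoate an allylic ester. Both are sensitive to acid, to SN2' attack and to zerovalent palladium, and the two benzoates are sensitive to base and to acyl migration. The real difficulty is the oxygenated quaternary C1 with a defined relation to C2, together with the need to make the vinyl oxirane late and under mild conditions. The three oxygen substituents (one methyl ether, two benzoates) must also be differentiated.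

The key step exploits the fact that C6 is at once an oxirane carbon, allylic to C4=C5 and bonded to the quaternary C1. This is the retron of a carbonyl epoxidation in which C1 is a ketone carbon and C6 an allylic sulfonium ylide carbon. Atom labels C1–C7 of the target are used for all intermediates.

## Logic of the disconnections

17 to 16: the acyl C–O bond of the C3 benzoate is cut. A benzoate at C3 would sit β to the C1 ketone and next to the γ-carbon of the ylide in the key step, where it could leave by E1cB. It is therefore introduced last. The forward acylation must not open the vinyl oxirane.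

16 to 15: the O–Si bond at C3 is cut. A triisopropylsilyl ether is a non-leaving, non-chelating spectator at C3 during the ring closure. Its removal must be buffered so that no free alkoxide attacks the oxirane or the C7 ester.

15 to 12 (through 14 and 13): the C1–C6 bond and the O–C6 bond are cut together. This opens both rings and removes two stereocentres (C1 and C6), leaving an open chain with only C2 and C3 stereogenic, a C1 ketone and a (Z)-allylic C6 electrophile. In one sentence, the route is the base-triggered epoxy-annulation of the open-chain (Z)-allylic thiolanium ketone 13. The forward step must set C1 from C2 and must form the ylide faster than the ketone enolises.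

12 to 11 to 10: the C6–Br bond and then the O–H/O–Si bond at C6 are cut. The allylic electrophile is unmasked only at the end. The primary silyl ether must be removed in the presence of the secondary one at C3.

10 to 9: the C4=C5 Z-alkene is traced to an alkyne. The alkyne is inert to the dihydroxylation used for C1/C7 and fixes Z geometry on semi-hydrogenation. The reduction must stop at the alkene.

9 to 8 to 7 to 6: the C1=O bond, the C7–O acyl bond and the two C–O bonds at C1 and C7 are cut back to a terminal vinyl group. This turns the acyloxy ketone into a simple alkene that an allylmetal reagent can deliver. The forward steps need alkene-over-alkyne and primary-over-secondary selectivity.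

6 to 5 to 2 and 3 (through 4): the O–Si bond at C3 and then the C2–C3 bond are cut. Both stereocentres of the chain arise in one reagent-controlled alkoxyallylboration of an achiral ynal. The borane must add with high syn and facial selectivity.

2 to 1: the C4–CHO bond is cut (formylation of a terminal alkyne).

## Other disconnections considered

Alternative 1: This is the first idea that comes to mind. The oxirane C–O bonds are cut to give dienol A1 (C1=C6 and C4=C5, free C2-OH), as could be reached from a microbially produced trans-dihydroxy-dihydrobenzoate. Hydroxyl-directed epoxidation of C1=C6 would give epoxy alcohol A2, and O-methylation would finish. The directing group must be a free C2-OH, so the methyl ether has to be installed last on A2. A2 is a 2,3-epoxy alcohol prone to Payne rearrangement, and it has a neighbouring benzoate that can migrate. The chosen plan carries the methyl ether from the second step and never exposes a hydroxyl next to the oxirane.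

Alternative 2: The C4=C5 bond is cut, with ring-closing metathesis of the open-chain divinyl oxirane A3. This closes the ring but sets no stereocentre. C1 and C6 would have to be built in the open chain beforehand, for example by reagent-controlled epoxidation and a separate vinyl addition, and a ruthenium carbene would be formed next to the oxirane. The chosen key step creates C1 and C6 and both rings in one operation from a chain with only two stereocentres.

Alternative 3: Dearomatisation by microbial ipso,ortho-cis-dihydroxylation of the parent aromatic acid gives diol A4, followed by 1,4-oxygenation of the diene. The wild-type diol is (1S,2R), whereas mapping C1/C2 of 17 onto such a diol requires (1R,2S). The natural diol therefore leads into the enantiomeric series unless C–O bonds are inverted. The diene would also need a trans-1,4 introduction of the C3 oxygen and the C6–O bond, for which peracid or singlet-oxygen chemistry gives the wrong relative pattern. The chosen plan fixes the absolute configuration with a reagent available in both enantiomeric forms.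

Key step: step 10

Assumptions: 7 and 8 are carried as mixtures of C2 epimers (heptane numbering), because that carbon becomes the C1 ketone in step 6. (−)-Ipc2BOMe denotes the reagent made from (+)-α-pinene.

## Steps

Step 1
Reactants: 1 tert-butyldimethyl(prop-2-yn-1-yloxy)silane
Product: 2 4-[(tert-butyldimethylsilyl)oxy]but-2-ynal
Conditions: n-BuLi, THF, −78 °C; DMF, −78 to 0 °C; inverse quench into aq. KH2PO4/MTBE
Reagents that add atoms: N,N-dimethylformamide, CN(C)C=O
Why: Formylation of a lithium acetylide with DMF; the buffered inverse quench releases the ynal without conjugate addition of dimethylamine. No stereocentre is formed.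

Step 2
Reactants: 3 allyl methyl ether (3-methoxyprop-1-ene); 2 4-[(tert-butyldimethylsilyl)oxy]but-2-ynal
Product: 5 (3R,4R)-7-[(tert-butyldimethylsilyl)oxy]-3-methoxyhept-1-en-5-yn-4-ol, via methoxyallylborane 4 (not isolated)
Conditions: 3, s-BuLi, THF, −78 °C; (−)-Ipc2BOMe; BF3·OEt2; then 2, −78 °C; NaOH, H2O2, 0 °C to rt
Reagents that add atoms: none
Why: Brown γ-alkoxyallylboration through a closed chair transition state: the Z geometry of 4 gives the syn (threo) OMe/OH pair, and the isopinocampheyl groups from (+)-α-pinene direct attack to the Si face of the ynal. This fixes the future C3 as R and, through the syn relation, the future C2.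

Step 3
Reactants: 5 (3R,4R)-7-[(tert-butyldimethylsilyl)oxy]-3-methoxyhept-1-en-5-yn-4-ol
Product: 6 (3R,4R)-7-[(tert-butyldimethylsilyl)oxy]-3-methoxy-4-[(triisopropylsilyl)oxy]hept-1-en-5-yne
Conditions: TIPSOTf, 2,6-lutidine, CH2Cl2, −78 to 0 °C
Reagents that add atoms: triisopropylsilyl trifluoromethanesulfonate, CC(C)[Si](C(C)C)(C(C)C)OS(=O)(=O)C(F)(F)F
Why: Standard silylation of a hindered secondary alcohol with a silyl triflate. The bulky ether is stable to all later steps and can be told apart from the primary TBS ether.

Step 4
Reactants: 6 (3R,4R)-7-[(tert-butyldimethylsilyl)oxy]-3-methoxy-4-[(triisopropylsilyl)oxy]hept-1-en-5-yne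
Product: 7 (3R,4R)-7-[(tert-butyldimethylsilyl)oxy]-3-methoxy-4-[(triisopropylsilyl)oxy]hept-5-yne-1,2-diol (both C2 epimers)
Conditions: OsO4 (cat.), NMO, acetone/H2O, rt
Reagents that add atoms: N-methylmorpholine N-oxide, C[N+]1([O-])CCOCC1; water, O
Why: Upjohn dihydroxylation. The terminal alkene reacts and the alkyne is inert under these conditions; the new carbinol centre is not controlled because it is oxidised in step 6.

Step 5
Reactants: 7 (3R,4R)-7-[(tert-butyldimethylsilyl)oxy]-3-methoxy-4-[(triisopropylsilyl)oxy]hept-5-yne-1,2-diol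
Product: 8 (3R,4R)-7-[(tert-butyldimethylsilyl)oxy]-2-hydroxy-3-methoxy-4-[(triisopropylsilyl)oxy]hept-5-yn-1-yl benzoate (both C2 epimers)
Conditions: BzCl (1.05 equiv), 2,4,6-collidine, CH2Cl2, −40 to 0 °C
Reagents that add atoms: benzoyl chloride, O=C(Cl)c1ccccc1
Why: Kinetic acylation of the primary hydroxyl of a 1,2-diol with a hindered weak base; the secondary hydroxyl is flanked by the methoxy-bearing carbon and reacts more slowly.

Step 6
Reactants: 8 (3R,4R)-7-[(tert-butyldimethylsilyl)oxy]-2-hydroxy-3-methoxy-4-[(triisopropylsilyl)oxy]hept-5-yn-1-yl benzoate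
Product: 9 (3S,4R)-7-[(tert-butyldimethylsilyl)oxy]-3-methoxy-2-oxo-4-[(triisopropylsilyl)oxy]hept-5-yn-1-yl benzoate
Conditions: Dess–Martin periodinane, CH2Cl2, 0 °C to rt
Reagents that add atoms: none
Why: Dess–Martin oxidation is near neutral, so the α-methoxy stereocentre should not epimerise and the β-silyloxy group should not eliminate; both C2 epimers converge on one ketone.

Step 7
Reactants: 9 (3S,4R)-7-[(tert-butyldimethylsilyl)oxy]-3-methoxy-2-oxo-4-[(triisopropylsilyl)oxy]hept-5-yn-1-yl benzoate
Product: 10 (3S,4R,5Z)-7-[(tert-butyldimethylsilyl)oxy]-3-methoxy-2-oxo-4-[(triisopropylsilyl)oxy]hept-5-en-1-yl benzoate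
Conditions: H2 (1 atm), Pd/CaCO3 poisoned with Pb(OAc)2, quinoline, EtOAc, rt
Reagents that add atoms: none
Why: Lindlar semi-hydrogenation adds hydrogen syn to the alkyne and gives the Z-alkene needed for ring closure; the ketone, the ester and the silyl ethers are not reduced.

Step 8
Reactants: 10 (3S,4R,5Z)-7-[(tert-butyldimethylsilyl)oxy]-3-methoxy-2-oxo-4-[(triisopropylsilyl)oxy]hept-5-en-1-yl benzoate
Product: 11 (3S,4R,5Z)-7-hydroxy-3-methoxy-2-oxo-4-[(triisopropylsilyl)oxy]hept-5-en-1-yl benzoate
Conditions: HF·pyridine, pyridine, THF, 0 °C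
Reagents that add atoms: none
Why: Buffered HF cleaves the unhindered primary TBS ether much faster than the secondary triisopropylsilyl ether; acidic fluoride avoids base at the enolisable ketone.

Step 9
Reactants: 11 (3S,4R,5Z)-7-hydroxy-3-methoxy-2-oxo-4-[(triisopropylsilyl)oxy]hept-5-en-1-yl benzoate
Product: 12 (3S,4R,5Z)-7-bromo-3-methoxy-2-oxo-4-[(triisopropylsilyl)oxy]hept-5-en-1-yl benzoate
Conditions: CBr4, PPh3, CH2Cl2, −20 to 0 °C
Reagents that add atoms: carbon tetrabromide, BrC(Br)(Br)Br
Why: Appel bromination of a primary allylic alcohol under neutral conditions; direct SN2 displacement at the primary carbon should retain the Z geometry.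

Step 10
Reactants: 12 (3S,4R,5Z)-7-bromo-3-methoxy-2-oxo-4-[(triisopropylsilyl)oxy]hept-5-en-1-yl benzoate
Product: 15 [(1R,2S,3R,6R)-2-methoxy-3-[(triisopropylsilyl)oxy]-7-oxabicyclo[4.1.0]hept-4-en-1-yl]methyl benzoate, via thiolanium bromide 13 (not isolated), via betaine 14 (not isolated)
Conditions: tetrahydrothiophene (3 equiv), MeCN, rt; evaporate; phosphazene base P2-Et (1.05 equiv), CH2Cl2 (0.01 M), −78 to −20 °C
Reagents that add atoms: none
Why: This is an intramolecular Corey–Chaykovsky epoxy-annulation; the closest known type is the ring-forming epoxidation of a ketone by a tethered allylic sulfonium ylide. S-Alkylation gives 13, and the base removes the most acidic proton (C6–H, between S+ and the C4=C5 π-system) to give the allyl ylide. Its α-carbon C6 adds to the C1 ketone in a 6-exo-trig closure; γ-attack would require a four-membered ring, and the Z-alkene holds C6 within bonding distance of C1. In the half-chair transition state the C2 methoxy group lies antiperiplanar to the forming C1–C6 bond (polar Felkin–Anh), with the C3 silyloxy group and C7 equatorial, so the alkoxide develops axial and cis to the methoxy group: C1 is set by C2. Only betaine 14, with O− and S+ trans-diaxial, reaches the antiperiplanar geometry for the 3-exo-tet displacement of tetrahydrothiophene, which inverts C6 and gives the cis-fused oxirane: C6 follows from C1. Betaines with O− and S+ cis cannot close and should revert; the other trans betaine could close only with the C2 and C3 substituents axial and a 1,3-diaxial O−/silyloxy contact. The step needs ylide formation to beat enolisation at C2, which is secured by the cationic C–H acid, one equivalent of a metal-free non-nucleophilic base at −78 °C and a C3 silyl ether that cannot leave by E1cB. It also needs cyclisation to beat bimolecular epoxidation, which is secured by high dilution.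

Step 11
Reactants: 15 [(1R,2S,3R,6R)-2-methoxy-3-[(triisopropylsilyl)oxy]-7-oxabicyclo[4.1.0]hept-4-en-1-yl]methyl benzoate
Product: 16 [(1R,2S,3R,6R)-3-hydroxy-2-methoxy-7-oxabicyclo[4.1.0]hept-4-en-1-yl]methyl benzoate
Conditions: TBAF, AcOH (1:1), THF, 0 °C to rt
Reagents that add atoms: none
Why: Fluoride desilylation buffered with acetic acid, so that no free alkoxide builds up next to the vinyl oxirane or the C7 benzoate. The C3 hydroxyl is not adjacent to an oxirane carbon, so no Payne pathway exists.

Step 12
Reactants: 16 [(1R,2S,3R,6R)-3-hydroxy-2-methoxy-7-oxabicyclo[4.1.0]hept-4-en-1-yl]methyl benzoate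
Product: 17 [(1R,2S,3R,6R)-3-(benzoyloxy)-2-methoxy-7-oxabicyclo[4.1.0]hept-4-en-1-yl]methyl benzoate
Conditions: BzCl, pyridine, DMAP (cat.), CH2Cl2, 0 °C
Reagents that add atoms: benzoyl chloride, O=C(Cl)c1ccccc1
Why: Acylation of a secondary allylic alcohol under mildly basic, non-acidic conditions that a vinyl oxirane tolerates; no stereocentre is touched.

## Compound list

1 | tert-butyldimethyl(prop-2-yn-1-yloxy)silane | C#CCO[Si](C)(C)C(C)(C)C | starting material
2 | 4-[(tert-butyldimethylsilyl)oxy]but-2-ynal | O=CC#CCO[Si](C)(C)C(C)(C)C | intermediate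
3 | allyl methyl ether (3-methoxyprop-1-ene) | COCC=C | starting material
4 | [(2Z)-3-methoxyprop-2-en-1-yl]bis[(1R,2S,3R,5R)-2,6,6-trimethylbicyclo[3.1.1]heptan-3-yl]borane | CO/C=C\CB([C@@H]1C[C@@H]2C[C@H]([C@H]1C)C2(C)C)[C@@H]1C[C@@H]2C[C@H]([C@H]1C)C2(C)C | intermediate
5 | (3R,4R)-7-[(tert-butyldimethylsilyl)oxy]-3-methoxyhept-1-en-5-yn-4-ol | C=C[C@@H](OC)[C@H](O)C#CCO[Si](C)(C)C(C)(C)C | intermediate
6 | (3R,4R)-7-[(tert-butyldimethylsilyl)oxy]-3-methoxy-4-[(triisopropylsilyl)oxy]hept-1-en-5-yne | C=C[C@@H](OC)[C@H](O[Si](C(C)C)(C(C)C)C(C)C)C#CCO[Si](C)(C)C(C)(C)C | intermediate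
7 | (3R,4R)-7-[(tert-butyldimethylsilyl)oxy]-3-methoxy-4-[(triisopropylsilyl)oxy]hept-5-yne-1,2-diol (both C2 epimers) | OCC(O)[C@@H](OC)[C@H](O[Si](C(C)C)(C(C)C)C(C)C)C#CCO[Si](C)(C)C(C)(C)C | intermediate
8 | (3R,4R)-7-[(tert-butyldimethylsilyl)oxy]-2-hydroxy-3-methoxy-4-[(triisopropylsilyl)oxy]hept-5-yn-1-yl benzoate (both C2 epimers) | O=C(OCC(O)[C@@H](OC)[C@H](O[Si](C(C)C)(C(C)C)C(C)C)C#CCO[Si](C)(C)C(C)(C)C)c1ccccc1 | intermediate
9 | (3S,4R)-7-[(tert-butyldimethylsilyl)oxy]-3-methoxy-2-oxo-4-[(triisopropylsilyl)oxy]hept-5-yn-1-yl benzoate | O=C(COC(=O)c1ccccc1)[C@@H](OC)[C@H](O[Si](C(C)C)(C(C)C)C(C)C)C#CCO[Si](C)(C)C(C)(C)C | intermediate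
10 | (3S,4R,5Z)-7-[(tert-butyldimethylsilyl)oxy]-3-methoxy-2-oxo-4-[(triisopropylsilyl)oxy]hept-5-en-1-yl benzoate | O=C(COC(=O)c1ccccc1)[C@@H](OC)[C@H](O[Si](C(C)C)(C(C)C)C(C)C)/C=C\CO[Si](C)(C)C(C)(C)C | intermediate
11 | (3S,4R,5Z)-7-hydroxy-3-methoxy-2-oxo-4-[(triisopropylsilyl)oxy]hept-5-en-1-yl benzoate | O=C(COC(=O)c1ccccc1)[C@@H](OC)[C@H](O[Si](C(C)C)(C(C)C)C(C)C)/C=C\CO | intermediate
12 | (3S,4R,5Z)-7-bromo-3-methoxy-2-oxo-4-[(triisopropylsilyl)oxy]hept-5-en-1-yl benzoate | O=C(COC(=O)c1ccccc1)[C@@H](OC)[C@H](O[Si](C(C)C)(C(C)C)C(C)C)/C=C\CBr | intermediate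
13 | 1-[(2Z,4R,5S)-7-(benzoyloxy)-5-methoxy-6-oxo-4-[(triisopropylsilyl)oxy]hept-2-en-1-yl]thiolan-1-ium bromide | O=C(COC(=O)c1ccccc1)[C@@H](OC)[C@H](O[Si](C(C)C)(C(C)C)C(C)C)/C=C\C[S+]1CCCC1.[Br-] | intermediate
14 | (1S,2S,3R,6S)-1-[(benzoyloxy)methyl]-2-methoxy-6-(thiolan-1-ium-1-yl)-3-[(triisopropylsilyl)oxy]cyclohex-4-en-1-olate | CO[C@H]1[C@H](O[Si](C(C)C)(C(C)C)C(C)C)C=C[C@H]([S+]2CCCC2)[C@]1([O-])COC(=O)c1ccccc1 | intermediate
15 | [(1R,2S,3R,6R)-2-methoxy-3-[(triisopropylsilyl)oxy]-7-oxabicyclo[4.1.0]hept-4-en-1-yl]methyl benzoate | CO[C@H]1[C@H](O[Si](C(C)C)(C(C)C)C(C)C)C=C[C@H]2O[C@]21COC(=O)c1ccccc1 | intermediate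
16 | [(1R,2S,3R,6R)-3-hydroxy-2-methoxy-7-oxabicyclo[4.1.0]hept-4-en-1-yl]methyl benzoate | CO[C@H]1[C@H](O)C=C[C@H]2O[C@]21COC(=O)c1ccccc1 | intermediate
17 | [(1R,2S,3R,6R)-3-(benzoyloxy)-2-methoxy-7-oxabicyclo[4.1.0]hept-4-en-1-yl]methyl benzoate | CO[C@H]1[C@H](OC(=O)c2ccccc2)C=C[C@H]2O[C@]21COC(=O)c1ccccc1 | target

## Step count and least certain steps

Total steps: 12. Longest linear sequence: 12 steps (1 to 17); 3 enters in step 2 without separate steps.

Step 10 (key step). Several things may go wrong:
- Proton transfer from C2 to the ylide, or direct enolisation, may compete with cyclisation and erode C2.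
- The ketone may be attacked on the other face, giving the oxirane trans to the methoxy group.
- A cis betaine that cannot close may be trapped by transfer of the C7 benzoyl group to the C1 alkoxide.
- The allylic sulfonium salt may isomerise from Z to E, so that C6 can no longer reach C1.

Step 2. Facial or syn/anti selectivity may be incomplete with a small linear ynal, and the (Z)-allylborane may partly lose its geometry before it adds, which would give the anti isomer. The fallback replaces reagent control by auxiliary control and sets out from 2: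
- (S)-4-Benzyloxazolidin-2-one is acylated with methoxyacetyl chloride to (S)-4-benzyl-3-(methoxyacetyl)oxazolidin-2-one F1.
- Its dibutylboron enolate (Bu2BOTf, iPr2NEt, CH2Cl2, −78 °C) adds to 2 in an Evans syn-aldol reaction to give the (2S,3R) adduct F2.
- Transamidation (MeONHMe·HCl, AlMe3) gives Weinreb amide F3.
- Silylation with TIPSOTf gives the silyl ether F4.
- Reduction with DIBAL at −78 °C gives aldehyde F5.
- Wittig methylenation with Ph3P=CH2 returns to the route at 6.

Step 8. Site selectivity between the two silyl ethers may be lost. The freed hydroxyl may also add reversibly to the activated ketone (seven-membered hemiketal) and slow the bromination in step 9, where allylic transposition or Z-to-E isomerisation may occur. The fallback avoids the free hydroxy ketone altogether. It sets out from 10 and converts the primary silyl ether directly into the bromide with Ph3PBr2 in CH2Cl2, a known silyl-ether-to-bromide exchange that leaves the hindered secondary silyl ether untouched. It returns to the route at 12.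

Step 11. The alkoxide formed on desilylation may open the vinyl oxirane in an SN2' sense or take the benzoyl group from C7, and cleavage of the hindered secondary silyl ether may be slow enough to allow this. The fallback avoids a free alkoxide. It sets out from 15 and exchanges the silyl ether directly for the benzoate with benzoyl fluoride and a catalytic anhydrous fluoride source (fluoride-catalysed acyl transfer to a silyl ether). It returns to the route at 17.

## Further compounds

F1 | step 2 | (S)-4-benzyl-3-(methoxyacetyl)oxazolidin-2-one | O=C1OC[C@H](Cc2ccccc2)N1C(=O)COC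
F2 | step 2 | (S)-4-benzyl-3-[(2S,3R)-6-[(tert-butyldimethylsilyl)oxy]-3-hydroxy-2-methoxyhex-4-ynoyl]oxazolidin-2-one | O=C1OC[C@H](Cc2ccccc2)N1C(=O)[C@@H](OC)[C@H](O)C#CCO[Si](C)(C)C(C)(C)C
F3 | step 2 | (2S,3R)-6-[(tert-butyldimethylsilyl)oxy]-3-hydroxy-N,2-dimethoxy-N-methylhex-4-ynamide | CON(C)C(=O)[C@@H](OC)[C@H](O)C#CCO[Si](C)(C)C(C)(C)C
F4 | step 2 | (2S,3R)-6-[(tert-butyldimethylsilyl)oxy]-N,2-dimethoxy-N-methyl-3-[(triisopropylsilyl)oxy]hex-4-ynamide | CON(C)C(=O)[C@@H](OC)[C@H](O[Si](C(C)C)(C(C)C)C(C)C)C#CCO[Si](C)(C)C(C)(C)C
F5 | step 2 | (2S,3R)-6-[(tert-butyldimethylsilyl)oxy]-2-methoxy-3-[(triisopropylsilyl)oxy]hex-4-ynal | O=C[C@@H](OC)[C@H](O[Si](C(C)C)(C(C)C)C(C)C)C#CCO[Si](C)(C)C(C)(C)C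
F0 | step 8 | none | none
F0 | step 11 | none | none
A1 | alternative 1 | {(5R,6R)-5-(benzoyloxy)-6-hydroxycyclohexa-1,3-dien-1-yl}methyl benzoate | O[C@H]1[C@H](OC(=O)c2ccccc2)C=CC=C1COC(=O)c1ccccc1
A2 | alternative 1 | [(1S,2S,3R,6R)-3-(benzoyloxy)-2-hydroxy-7-oxabicyclo[4.1.0]hept-4-en-1-yl]methyl benzoate (the C2 alcohol corresponding to 17) | O[C@H]1[C@H](OC(=O)c2ccccc2)C=C[C@H]2O[C@]21COC(=O)c1ccccc1
A3 | alternative 2 | open-chain divinyl oxirane: {2-[(1S,2R)-2-(benzoyloxy)-1-methoxybut-3-en-1-yl]-3-vinyloxiran-2-yl}methyl benzoate, oxirane carbons configured as C1 and C6 of 17 | C=C[C@@H](OC(=O)c1ccccc1)[C@H](OC)[C@]1(COC(=O)c2ccccc2)O[C@@H]1C=C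
A4 | alternative 3 | (1S,2R)-1,2-dihydroxycyclohexa-3,5-diene-1-carboxylic acid | O[C@@]1(C(=O)O)C=CC=C[C@H]1O
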